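**Retrosynthetic overview**

1. The target is cut first at the two phenol O–H bonds (isopropyl ethers) and at the aryl–vinyl bond of the stilbene, which gives a ring C aryl bromide and 4-isopropoxystyrene (ring D) as Heck partners.
2. Key disconnection: in ring C the carbon bonded to the diarylmethine carbon C-1 (C-1') and the adjacent methoxy-bearing carbon (C-2') are cut together. C-1' lies between two OMe carbons (C-2', C-6'), so ring C is a 5-bromo-3-methoxybenzyne that has taken up OMe and C-1 across its triple bond from the C-1–OMe bond of an (S)-benzylic methyl ether.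
3. The ether (rings A and B, C-1 to C-3) comes from asymmetric transfer hydrogenation of a dihydrochalcone, itself made by Claisen–Schmidt condensation and alkene hydrogenation.
4. The ortho-silylaryl triflate comes from 4-bromo-2-methoxyphenol by ortho-bromination, O-silylation, retro-Brook shift and triflation.
5. No ring is formed: rings A, B, C and D are all bought as benzene rings. C-1 is the only stereocentre, set by the transfer hydrogenation and carried through the key step.

Key step: step 9

Remark 1: C-1 of the target is read as (S) (ring C > ring A > CH2 > H). A retentive shift therefore needs the (S)-ether, hence the (S,S) catalyst in step 4.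
Remark 2: the ring B phenol is carried as an isopropyl ether and ring C carries bromine. An acetal-type protecting group, a crown ether or an ethereal solvent would offer the aryne a second dialkyl-ether oxygen, and a carbonyl substituent would not survive the butyllithium used to make the silyl triflate. The bromine also allows a direct Heck coupling.
Remark 3: 4-bromo-2-methoxyphenol and 4-isopropoxybenzaldehyde are taken as catalogue compounds.

**Route**

Step 1
Reactants: 1 4-hydroxy-2-methoxybenzaldehyde
Product: 2 4-isopropoxy-2-methoxybenzaldehyde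
Conditions: 2-bromopropane, K2CO3, DMF, 60 °C
Reagents that add atoms: 2-bromopropane, CC(C)Br
Why: Williamson ether synthesis on the acidic para-formyl phenoxide; the resulting aryl isopropyl ether oxygen is conjugated to ring B, so it should not compete for the aryne later, and it survives base, hydrogenation and fluoride.

Step 2
Reactants: 2 4-isopropoxy-2-methoxybenzaldehyde; 3 4'-methoxyacetophenone
Product: 4 (E)-3-(4-isopropoxy-2-methoxyphenyl)-1-(4-methoxyphenyl)prop-2-en-1-one
Conditions: KOH, EtOH, rt
Reagents that add atoms: none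
Why: Claisen–Schmidt aldol condensation; the ketone enolate adds to the non-enolisable aldehyde and E1cB dehydration should give the conjugated (E)-enone.

Step 3
Reactants: 4 (E)-3-(4-isopropoxy-2-methoxyphenyl)-1-(4-methoxyphenyl)prop-2-en-1-one
Product: 5 3-(4-isopropoxy-2-methoxyphenyl)-1-(4-methoxyphenyl)propan-1-one
Conditions: H2 (1 atm), Pd/C, Ph2S (cat.), EtOAc, rt
Reagents that add atoms: none
Why: Heterogeneous catalytic hydrogenation of the conjugated C=C; diphenyl sulfide moderates Pd/C so that the electron-rich aryl ketone and the aryl ethers should be left untouched.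

Step 4
Reactants: 5 3-(4-isopropoxy-2-methoxyphenyl)-1-(4-methoxyphenyl)propan-1-one
Product: 6 (1S)-3-(4-isopropoxy-2-methoxyphenyl)-1-(4-methoxyphenyl)propan-1-ol
Conditions: RuCl[(S,S)-TsDPEN](p-cymene) (1 mol %), HCO2H/Et3N (5:2), EtOAc, 40 °C
Reagents that add atoms: none
Why: Noyori asymmetric transfer hydrogenation; the (S,S) catalyst should deliver hydride to the Re face of the aryl alkyl ketone through the outer-sphere six-membered transition state (arene CH–π contact with ring A), setting C-1 as (S) in the same sense as for acetophenone.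

Step 5
Reactants: 6 (1S)-3-(4-isopropoxy-2-methoxyphenyl)-1-(4-methoxyphenyl)propan-1-ol
Product: 7 (S)-1-methoxy-1-(4-methoxyphenyl)-3-(4-isopropoxy-2-methoxyphenyl)propane
Conditions: NaH, MeI, THF, 0 °C → rt
Reagents that add atoms: iodomethane, CI
Why: Williamson O-methylation of the alkoxide; no bond to C-1 is broken, so the (S) configuration should be kept.

Step 6
Reactants: 8 4-bromo-2-methoxyphenol
Product: 9 2,4-dibromo-6-methoxyphenol
Conditions: Br2 (1.0 equiv), AcOH, rt
Reagents that add atoms: bromine, BrBr
Why: Electrophilic aromatic bromination; the free hydroxyl group directs to its only open ortho position, as in the bromination of other 4-substituted guaiacols.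

Step 7
Reactants: 9 2,4-dibromo-6-methoxyphenol
Product: 10 (2,4-dibromo-6-methoxyphenoxy)trimethylsilane
Conditions: HMDS, THF, reflux; evaporate
Reagents that add atoms: hexamethyldisilazane, C[Si](C)(C)N[Si](C)(C)C
Why: O-silylation of the phenol with hexamethyldisilazane; ammonia is the only by-product, so the crude silyl ether should be usable after evaporation.

Step 8
Reactants: 10 (2,4-dibromo-6-methoxyphenoxy)trimethylsilane
Product: 13 4-bromo-2-methoxy-6-(trimethylsilyl)phenyl trifluoromethanesulfonate, via (5-bromo-3-methoxy-2-trimethylsilyloxyphenyl)lithium 11 (not isolated), via lithium 4-bromo-2-methoxy-6-(trimethylsilyl)phenoxide 12 (not isolated)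
Conditions: n-BuLi (1.0 equiv), THF, −78 °C; then Tf2O, −78 °C → rt
Reagents that add atoms: trifluoromethanesulfonic anhydride, O=S(=O)(OS(=O)(=O)C(F)(F)F)C(F)(F)F
Why: Bromine–lithium exchange should occur at the bromine ortho to the silyloxy group (the oxygen-flanked, more stabilised aryllithium; any para-lithiated material re-equilibrates by ArLi/ArBr exchange), the 1,3 O-to-C silyl shift (retro-Brook rearrangement) makes this irreversible, and O-triflation of the phenoxide completes the ortho-silylaryl triflate.

Step 9
Reactants: 7 (S)-1-methoxy-1-(4-methoxyphenyl)-3-(4-isopropoxy-2-methoxyphenyl)propane; 13 4-bromo-2-methoxy-6-(trimethylsilyl)phenyl trifluoromethanesulfonate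
Product: 16 5-bromo-2-[(1S)-3-(4-isopropoxy-2-methoxyphenyl)-1-(4-methoxyphenyl)propyl]-1,3-dimethoxybenzene, via 5-bromo-3-methoxybenzyne 14 (not isolated), via aryloxonium aryl-anion zwitterion 15 (not isolated)
Conditions: TBAT (2.5 equiv), toluene, 50 °C; 7 limiting at high concentration, 13 (2 equiv) added over 6 h; no ethereal solvent or crown ether
Reagents that add atoms: none
Why: Proposed new method: fluoride removes the silyl group of 13 and triflate leaves to give aryne 14, whose triple bond is distorted by the flanking methoxy group, so the ether oxygen of 7 should add at the aryne carbon remote from OMe and place the aryl anion of zwitterion 15 ortho to OMe; ionisation of the O–C-1 bond, made easy by the aryloxonium leaving group and the 4-methoxyphenyl group, and collapse of the contact ion pair onto the neighbouring carbanion would complete a formal σ-insertion of the aryne into the benzylic C–O bond. The closest known reactions are aryne σ-insertions into C–N and C–S bonds through onium zwitterions and Stevens-type 1,2-shifts of benzylic groups in onium ylides. No ring is closed; the two new skeletal bonds are C-2'–OMe and C-1'–C-1 of ring C. The stereocentre at C-1 is transferred, not created: the carbanion lies on the same side as the departing oxygen, so front-side recombination within the solvent cage in toluene should give retention, (S)-7 to (S)-16. The step needs O-attack at the distal aryne carbon (secured by the 3-methoxy group of 14), attack by the benzylic ether oxygen alone (it is the only dialkyl-ether oxygen present, since acetals, crown ethers and ethereal solvents are excluded), and a shift that outruns β-hydrogen abstraction and protonation of the aryl anion (favoured by the cation-stabilising ring A and the aprotic medium).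

Step 10
Reactants: 17 4-isopropoxybenzaldehyde
Product: 18 4-isopropoxystyrene
Conditions: Ph3PCH3Br, KOtBu, THF, 0 °C → rt
Reagents that add atoms: methyltriphenylphosphonium bromide, C[P+](c1ccccc1)(c1ccccc1)c1ccccc1.[Br-]
Why: Wittig methylenation of a non-enolisable aromatic aldehyde with the unstabilised ylide.

Step 11
Reactants: 16 5-bromo-2-[(1S)-3-(4-isopropoxy-2-methoxyphenyl)-1-(4-methoxyphenyl)propyl]-1,3-dimethoxybenzene; 18 4-isopropoxystyrene
Product: 19 5-[(E)-2-(4-isopropoxyphenyl)ethenyl]-2-[(1S)-3-(4-isopropoxy-2-methoxyphenyl)-1-(4-methoxyphenyl)propyl]-1,3-dimethoxybenzene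
Conditions: Pd(OAc)2 (5 mol %), P(o-tol)3, Et3N, DMF, 100 °C
Reagents that add atoms: none
Why: Mizoroki–Heck reaction; oxidative addition of the unhindered aryl bromide, syn-insertion at the terminal carbon of the styrene and syn-β-hydride elimination should give the (E)-stilbene, while the non-acidic C-1–H is untouched.

Step 12
Reactants: 19 5-[(E)-2-(4-isopropoxyphenyl)ethenyl]-2-[(1S)-3-(4-isopropoxy-2-methoxyphenyl)-1-(4-methoxyphenyl)propyl]-1,3-dimethoxybenzene
Product: 20 4-[(3S)-3-{4-[(E)-2-(4-hydroxyphenyl)ethenyl]-2,6-dimethoxyphenyl}-3-(4-methoxyphenyl)propyl]-3-methoxyphenol (CNP0182684.1)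
Conditions: BCl3 (6 equiv), CH2Cl2, −78 → 0 °C; then H2O
Reagents that add atoms: none
Why: Lewis-acid dealkylation of aryl ethers; BCl3 at low temperature should cleave the two secondary-alkyl (isopropyl) aryl ethers in preference to the four isolated aryl methyl ethers, and no bond to C-1 is involved.

**Compound list**

1 | 4-hydroxy-2-methoxybenzaldehyde | COc1cc(O)ccc1C=O | starting material
2 | 4-isopropoxy-2-methoxybenzaldehyde | COc1cc(OC(C)C)ccc1C=O | intermediate
3 | 4'-methoxyacetophenone | COc1ccc(cc1)C(C)=O | starting material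
4 | (E)-3-(4-isopropoxy-2-methoxyphenyl)-1-(4-methoxyphenyl)prop-2-en-1-one | COc1ccc(cc1)C(=O)/C=C/c1ccc(OC(C)C)cc1OC | intermediate
5 | 3-(4-isopropoxy-2-methoxyphenyl)-1-(4-methoxyphenyl)propan-1-one | COc1ccc(cc1)C(=O)CCc1ccc(OC(C)C)cc1OC | intermediate
6 | (1S)-3-(4-isopropoxy-2-methoxyphenyl)-1-(4-methoxyphenyl)propan-1-ol | COc1ccc([C@H](CCc2ccc(OC(C)C)cc2OC)O)cc1 | intermediate
7 | (S)-1-methoxy-1-(4-methoxyphenyl)-3-(4-isopropoxy-2-methoxyphenyl)propane | COc1ccc([C@H](CCc2ccc(OC(C)C)cc2OC)OC)cc1 | intermediate
8 | 4-bromo-2-methoxyphenol | COc1cc(Br)ccc1O | starting material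
9 | 2,4-dibromo-6-methoxyphenol | COc1cc(Br)cc(Br)c1O | intermediate
10 | (2,4-dibromo-6-methoxyphenoxy)trimethylsilane | COc1cc(Br)cc(Br)c1O[Si](C)(C)C | intermediate
11 | (5-bromo-3-methoxy-2-trimethylsilyloxyphenyl)lithium | COc1cc(Br)cc([Li])c1O[Si](C)(C)C | intermediate
12 | lithium 4-bromo-2-methoxy-6-(trimethylsilyl)phenoxide | COc1cc(Br)cc([Si](C)(C)C)c1O[Li] | intermediate
13 | 4-bromo-2-methoxy-6-(trimethylsilyl)phenyl trifluoromethanesulfonate | COc1cc(Br)cc([Si](C)(C)C)c1OS(=O)(=O)C(F)(F)F | intermediate
14 | 5-bromo-3-methoxybenzyne (5-bromo-3-methoxy-1,2-didehydrobenzene) | COC1=CC(Br)=CC#C1 | intermediate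
15 | aryloxonium aryl-anion zwitterion from O-arylation of 7 by 14 | COc1ccc([C@H](CCc2ccc(OC(C)C)cc2OC)[O+](C)C2=CC(Br)=CC(OC)=[C-]2)cc1 | intermediate
16 | 5-bromo-2-[(1S)-3-(4-isopropoxy-2-methoxyphenyl)-1-(4-methoxyphenyl)propyl]-1,3-dimethoxybenzene | COc1ccc([C@H](CCc2ccc(OC(C)C)cc2OC)c2c(OC)cc(Br)cc2OC)cc1 | intermediate
17 | 4-isopropoxybenzaldehyde | CC(C)Oc1ccc(C=O)cc1 | starting material
18 | 4-isopropoxystyrene | CC(C)Oc1ccc(C=C)cc1 | intermediate
19 | 5-[(E)-2-(4-isopropoxyphenyl)ethenyl]-2-[(1S)-3-(4-isopropoxy-2-methoxyphenyl)-1-(4-methoxyphenyl)propyl]-1,3-dimethoxybenzene | COc1ccc([C@H](CCc2ccc(OC(C)C)cc2OC)c2c(OC)cc(/C=C/c3ccc(OC(C)C)cc3)cc2OC)cc1 | intermediate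
20 | 4-[(3S)-3-{4-[(E)-2-(4-hydroxyphenyl)ethenyl]-2,6-dimethoxyphenyl}-3-(4-methoxyphenyl)propyl]-3-methoxyphenol | COc1ccc([C@H](CCc2ccc(O)cc2OC)c2c(OC)cc(/C=C/c3ccc(O)cc3)cc2OC)cc1 | target

**Step count**

Total: 12 steps. Longest linear sequence: 8 steps (steps 1, 2, 3, 4, 5, 9, 11, 12).

**Steps most likely to fail**

Step 9. The ether oxygen may be too weak a nucleophile, so that the aryne is consumed by fluoride or by itself. The zwitterion may also go astray: the aryl anion may abstract a β-hydrogen (loss of the ether as an alkene) or an α-hydrogen (ylide formation), or the ion pair may separate before recombination, eroding the configuration at C-1.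
Fallback by known chemistry, from ketone 5 back to 16: 5 would be reduced with the enantiomeric catalyst RuCl[(R,R)-TsDPEN](p-cymene) to (1R)-3-(4-isopropoxy-2-methoxyphenyl)-1-(4-methoxyphenyl)propan-1-ol F1. This would be carbamoylated (NaH, iPr2NCOCl) to (1R)-3-(4-isopropoxy-2-methoxyphenyl)-1-(4-methoxyphenyl)propyl N,N-diisopropylcarbamate F2. Lithiation–borylation would follow: deprotonation with s-BuLi in Et2O at −78 °C (retention), addition of 2-(4-bromo-2,6-dimethoxyphenyl)-5,5-dimethyl-1,3,2-dioxaborinane, and a 1,2-metallate shift promoted by MgBr2/MeOH, in which the aryl group migrates anti to the carbamate. This should give the tertiary boronic ester (S)-2-[1-(4-bromo-2,6-dimethoxyphenyl)-3-(4-isopropoxy-2-methoxyphenyl)-1-(4-methoxyphenyl)propyl]-5,5-dimethyl-1,3,2-dioxaborinane F3. Stereoretentive protodeboronation with TBAF·3H2O would then give 16. The net replacement of oxygen by aryl is invertive in this sequence, which is why the (R)-alcohol is used.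

Step 8. Exchange at the wrong bromine, or double exchange, would lead to loss of the para bromine or to a mis-silylated phenol.
Fallback, from 8 back to 13, never carrying two bromines: 8 would be converted (NaH, Et2NCOCl) into 4-bromo-2-methoxyphenyl N,N-diethylcarbamate F4. Directed ortho-metalation with lithium 2,2,6,6-tetramethylpiperidide (LiTMP) in the presence of TMSCl at −78 °C would silylate the only free position ortho to the carbamate and give 4-bromo-2-methoxy-6-(trimethylsilyl)phenyl N,N-diethylcarbamate F5. Reductive removal of the carbamoyl group with Cp2Zr(H)Cl in THF would give 4-bromo-2-methoxy-6-(trimethylsilyl)phenol F6, and Tf2O/pyridine would give 13.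

Step 12. Over-dealkylation of methyl ethers, acid-induced addition or oligomerisation at the electron-rich hydroxystilbene, or reversible ipso-protonation of ring C could erode material or configuration.
Fallback, from 16 back to 20, with the Lewis-acid step moved ahead of stilbene formation and a basic final step: 16 would be treated with BCl3 (CH2Cl2, −78 → 0 °C) to give 4-[(3S)-3-(4-bromo-2,6-dimethoxyphenyl)-3-(4-methoxyphenyl)propyl]-3-methoxyphenol F7. Heck coupling of F7 with 4-acetoxystyrene (Pd(OAc)2, P(o-tol)3, Et3N, DMF) would give 4-[(E)-2-{4-[(1S)-3-(4-hydroxy-2-methoxyphenyl)-1-(4-methoxyphenyl)propyl]-3,5-dimethoxyphenyl}ethenyl]phenyl acetate F8. Methanolysis (K2CO3, MeOH, rt) would give 20.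

**Further compounds**

F1 | step 9 | (1R)-3-(4-isopropoxy-2-methoxyphenyl)-1-(4-methoxyphenyl)propan-1-ol | COc1ccc([C@@H](CCc2ccc(OC(C)C)cc2OC)O)cc1
F2 | step 9 | (1R)-3-(4-isopropoxy-2-methoxyphenyl)-1-(4-methoxyphenyl)propyl N,N-diisopropylcarbamate | COc1ccc([C@@H](CCc2ccc(OC(C)C)cc2OC)OC(=O)N(C(C)C)C(C)C)cc1
F3 | step 9 | (S)-2-[1-(4-bromo-2,6-dimethoxyphenyl)-3-(4-isopropoxy-2-methoxyphenyl)-1-(4-methoxyphenyl)propyl]-5,5-dimethyl-1,3,2-dioxaborinane | COc1ccc([C@](B2OCC(C)(C)CO2)(CCc2ccc(OC(C)C)cc2OC)c2c(OC)cc(Br)cc2OC)cc1
F4 | step 8 | 4-bromo-2-methoxyphenyl N,N-diethylcarbamate | CCN(CC)C(=O)Oc1ccc(Br)cc1OC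
F5 | step 8 | 4-bromo-2-methoxy-6-(trimethylsilyl)phenyl N,N-diethylcarbamate | CCN(CC)C(=O)Oc1c(OC)cc(Br)cc1[Si](C)(C)C
F6 | step 8 | 4-bromo-2-methoxy-6-(trimethylsilyl)phenol | COc1cc(Br)cc([Si](C)(C)C)c1O
F7 | step 12 | 4-[(3S)-3-(4-bromo-2,6-dimethoxyphenyl)-3-(4-methoxyphenyl)propyl]-3-methoxyphenol | COc1ccc([C@H](CCc2ccc(O)cc2OC)c2c(OC)cc(Br)cc2OC)cc1
F8 | step 12 | 4-[(E)-2-{4-[(1S)-3-(4-hydroxy-2-methoxyphenyl)-1-(4-methoxyphenyl)propyl]-3,5-dimethoxyphenyl}ethenyl]phenyl acetate | COc1ccc([C@H](CCc2ccc(O)cc2OC)c2c(OC)cc(/C=C/c3ccc(OC(C)=O)cc3)cc2OC)cc1
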